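**Retrosynthetic overview**

1. Numbering: ring C (eight-membered) = C2(Me)=C3–C7–C8(OH)–C9(Me)–C18–C19–C20; ring D = C3–C4–C5(OH)–C6(Me)–C7; ring B = C9–C10–C11–C12(Me)–C17–C18; ring A = C12–C13–C14–C15(Me2)–C16–C17. The plan rests on C9, a methyl-bearing quaternary carbon bonded to the tertiary C18 inside ring B of the trans-fused A/B decalin.
2. Key disconnection C9–C18: a tertiary C9 radical, made by hydrogen-atom transfer to a 1,1-disubstituted alkene on the C12 arm, adds to C18 of a ring A enoate and closes ring B.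
3. Ring A precursor from dimedone: B-alkyl Suzuki arm, oxazaborolidine reduction, [2,3]-Wittig transfer to C17, hydroxyl-directed cyclopropanation and hydrogenolysis for the C12 methyl, Horner–Wadsworth–Emmons enoate.
4. Disconnection C7–C8: a ring D cyclopentenyl metal from (R)-4-silyloxycyclopentenone adds to the C8 aldehyde; C8 by Felkin–Anh reduction, C6/C7 by hydroxyl-directed hydrogenation.
5. Ring C last: ring-closing metathesis (C2=C20) of an isopropenyl carbinol with an allyl group, then reductive allylic transposition to C2=C3. Ring order: A, B, D (attached), C.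

Key step: step 16

Remark: the sense of the oxazaborolidine reduction and the facial preferences quoted follow the standard models and would be confirmed on the first batch.

**Route**

Step 1
Reactants: 1 dimedone
Product: 2 3-(2-methylpropoxy)-5,5-dimethylcyclohex-2-en-1-one
Conditions: 2-methylpropan-1-ol, p-TsOH·H2O (cat.), toluene, reflux, Dean–Stark
Reagents that add atoms: 2-methylpropan-1-ol, CC(C)CO
Why: Acid-catalysed vinylogous ester formation from the enolised symmetric 1,3-dione is driven by azeotropic removal of water and needs no regiocontrol.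

Step 2
Reactants: 2 3-(2-methylpropoxy)-5,5-dimethylcyclohex-2-en-1-one
Product: 4 5,5-dimethylcyclohex-2-en-1-one, via 3-(2-methylpropoxy)-5,5-dimethylcyclohex-2-en-1-ol 3 (not isolated)
Conditions: i-Bu2AlH, toluene, −78 to 0 °C; then 1 M HCl, THF, rt
Reagents that add atoms: water, O
Why: Stork–Danheiser transposition: 1,2-reduction of the vinylogous ester, then acid hydrolysis of the enol ether with loss of water gives the enone.

Step 3
Reactants: 4 5,5-dimethylcyclohex-2-en-1-one
Product: 5 2-iodo-5,5-dimethylcyclohex-2-en-1-one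
Conditions: I2, pyridine, CH2Cl2, 0 °C to rt
Reagents that add atoms: iodine, II
Why: α-Iodination of the enone by conjugate addition of pyridine, iodination of the enolate and elimination, so the halogen can only end up at C2.

Step 4
Reactants: 6 4,4-diethoxybut-1-ene; 5 2-iodo-5,5-dimethylcyclohex-2-en-1-one
Product: 8 2-(4,4-diethoxybutyl)-5,5-dimethylcyclohex-2-en-1-one, via 9-(4,4-diethoxybutyl)-9-borabicyclo[3.3.1]nonane 7 (not isolated)
Conditions: 6, 9-BBN-H, THF, rt; then 5, PdCl2(dppf) (5 mol%), AsPh3, Cs2CO3, DMF/H2O, rt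
Reagents that add atoms: none
Why: Anti-Markovnikov hydroboration followed by B-alkyl Suzuki–Miyaura coupling with the α-iodoenone installs the four-carbon arm (C11–C8) with C8 masked as an acetal.

Step 5
Reactants: 8 2-(4,4-diethoxybutyl)-5,5-dimethylcyclohex-2-en-1-one
Product: 9 (1S)-2-(4,4-diethoxybutyl)-5,5-dimethylcyclohex-2-en-1-ol
Conditions: (R)-2-methyl-CBS-oxazaborolidine (20 mol%), catecholborane, toluene, −78 °C
Reagents that add atoms: none
Why: Corey–Bakshi–Shibata 1,2-reduction in which the substituted alkenyl carbon acts as the large group, so hydride delivery by the (R)-catalyst should give the (S)-alcohol at C13.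

Step 6
Reactants: 9 (1S)-2-(4,4-diethoxybutyl)-5,5-dimethylcyclohex-2-en-1-ol
Product: 10 tributyl({[(1S)-2-(4,4-diethoxybutyl)-5,5-dimethylcyclohex-2-en-1-yl]oxy}methyl)stannane
Conditions: KH, Bu3SnCH2I, THF, 0 °C to rt
Reagents that add atoms: (iodomethyl)tributylstannane, CCCC[Sn](CCCC)(CCCC)CI
Why: Williamson etherification of the potassium alkoxide leaves the carbinol stereocentre untouched.

Step 7
Reactants: 10 tributyl({[(1S)-2-(4,4-diethoxybutyl)-5,5-dimethylcyclohex-2-en-1-yl]oxy}methyl)stannane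
Product: 12 [(1R)-2-(4,4-diethoxybutyl)-5,5-dimethylcyclohex-2-en-1-yl]methanol, via {[(1S)-2-(4,4-diethoxybutyl)-5,5-dimethylcyclohex-2-en-1-yl]oxy}methyllithium 11 (not isolated)
Conditions: n-BuLi, THF, −78 °C
Reagents that add atoms: none
Why: Tin–lithium exchange followed by [2,3]-Wittig (Wittig–Still) rearrangement, which is suprafacial, so the CH2OH carbon (C18) arrives at C17 on the face that carried the C13 oxygen and the alkene moves to C12=C13.

Step 8
Reactants: 12 [(1R)-2-(4,4-diethoxybutyl)-5,5-dimethylcyclohex-2-en-1-yl]methanol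
Product: 13 [1-(4,4-diethoxybutyl)-4,4-dimethylbicyclo[4.1.0]heptan-2-yl]methanol (cyclopropane CH2 cis to CH2OH)
Conditions: Et2Zn, CH2I2, CH2Cl2, −10 to 0 °C
Reagents that add atoms: diiodomethane, ICI
Why: Hydroxyl-directed Simmons–Smith cyclopropanation: the zinc alkoxide delivers CH2 to the alkene face syn to the hydroxymethyl group, which places the future C12 methyl carbon cis to C18.

Step 9
Reactants: 13 [1-(4,4-diethoxybutyl)-4,4-dimethylbicyclo[4.1.0]heptan-2-yl]methanol
Product: 14 [(1R,2R)-2-(4,4-diethoxybutyl)-2,5,5-trimethylcyclohexyl]methanol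
Conditions: H2 (3 bar), PtO2, AcOH, NaOAc, rt
Reagents that add atoms: none
Why: Catalytic hydrogenolysis of the cyclopropane at its least substituted bond (CH2–C13) should give the quaternary C12 methyl with retention at C12; sodium acetate buffers the acetal.

Step 10
Reactants: 14 [(1R,2R)-2-(4,4-diethoxybutyl)-2,5,5-trimethylcyclohexyl]methanol
Product: 15 (1R,2R)-2-(4,4-diethoxybutyl)-2,5,5-trimethylcyclohexane-1-carbaldehyde
Conditions: Dess–Martin periodinane, pyridine, CH2Cl2, 0 °C to rt
Reagents that add atoms: none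
Why: Dess–Martin oxidation under buffered, non-enolising conditions should keep the α-stereocentre C17.

Step 11
Reactants: 15 (1R,2R)-2-(4,4-diethoxybutyl)-2,5,5-trimethylcyclohexane-1-carbaldehyde
Product: 16 methyl (2E)-3-[(1S,2R)-2-(4,4-diethoxybutyl)-2,5,5-trimethylcyclohexyl]prop-2-enoate
Conditions: trimethyl phosphonoacetate, LiCl, DBU, MeCN, 0 °C
Reagents that add atoms: trimethyl phosphonoacetate, COC(=O)CP(=O)(OC)OC
Why: Horner–Wadsworth–Emmons olefination under Masamune–Roush conditions gives the (E)-enoate with a base too weak to epimerise the hindered C17.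

Step 12
Reactants: 16 methyl (2E)-3-[(1S,2R)-2-(4,4-diethoxybutyl)-2,5,5-trimethylcyclohexyl]prop-2-enoate
Product: 17 methyl (2E)-3-[(1S,2R)-2,5,5-trimethyl-2-(4-oxobutyl)cyclohexyl]prop-2-enoate
Conditions: 1 M HCl, THF, rt
Reagents that add atoms: water, O
Why: Acetal hydrolysis frees the C8 aldehyde while the enoate is inert to dilute acid.

Step 13
Reactants: 17 methyl (2E)-3-[(1S,2R)-2,5,5-trimethyl-2-(4-oxobutyl)cyclohexyl]prop-2-enoate
Product: 18 methyl (2E)-3-[(1S,2S)-2-(3-formylbut-3-en-1-yl)-2,5,5-trimethylcyclohexyl]prop-2-enoate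
Conditions: aq. CH2O (37%), pyrrolidine (10 mol%), propionic acid (10 mol%), i-PrOH, 45 °C
Reagents that add atoms: formaldehyde, C=O
Why: Organocatalytic α-methylenation (enamine Mannich condensation and elimination) puts the exocyclic methylene on C9, the only aldehyde α-CH2 in the molecule.

Step 14
Reactants: 18 methyl (2E)-3-[(1S,2S)-2-(3-formylbut-3-en-1-yl)-2,5,5-trimethylcyclohexyl]prop-2-enoate
Product: 19 methyl (2E)-3-{(1S,2S)-2-[3-(hydroxymethyl)but-3-en-1-yl]-2,5,5-trimethylcyclohexyl}prop-2-enoate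
Conditions: NaBH4, CeCl3·7H2O, MeOH, −40 °C
Reagents that add atoms: none
Why: Luche 1,2-reduction takes the enal to the allylic alcohol and leaves the enoate untouched.

Step 15
Reactants: 19 methyl (2E)-3-{(1S,2S)-2-[3-(hydroxymethyl)but-3-en-1-yl]-2,5,5-trimethylcyclohexyl}prop-2-enoate
Product: 20 methyl (2E)-3-[(1S,2S)-2-(3-{[tert-butyl(dimethyl)silyl]oxymethyl}but-3-en-1-yl)-2,5,5-trimethylcyclohexyl]prop-2-enoate
Conditions: TBSCl, imidazole, DMF, rt
Reagents that add atoms: tert-butyldimethylsilyl chloride, CC(C)(C)[Si](C)(C)Cl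
Why: Standard silylation of the primary allylic alcohol gives the cyclisation precursor.

Step 16
Reactants: 20 methyl (2E)-3-[(1S,2S)-2-(3-{[tert-butyl(dimethyl)silyl]oxymethyl}but-3-en-1-yl)-2,5,5-trimethylcyclohexyl]prop-2-enoate
Product: 21 methyl 2-[2-({[tert-butyl(dimethyl)silyl]oxy}methyl)-2,4a,7,7-tetramethyldecahydronaphthalen-1-yl]acetate (trans-decalin; C9 methyl axial)
Conditions: Fe(acac)3 (30 mol%), PhSiH3 (2.5 equiv), EtOH/ethylene glycol (5:1), 60 °C, 0.02 M
Reagents that add atoms: none
Why: Fe(acac)3 and PhSiH3 form an iron hydride that transfers a hydrogen atom to the terminal CH2 of the 1,1-disubstituted alkene, giving the tertiary C9 radical, which adds to C18 of the enoate; the α-ester radical is then reduced to the enolate and protonated by ethanol. The closest known reaction is the iron-hydride reductive olefin coupling (radical conjugate addition) in its intramolecular form. Ring B closes 6-exo-trig through a chair transition state built on the ring A chair, in which the enoate on C17 and the arm on C12 are trans-diequatorial because the axial C15 methyl forbids an axial C17 substituent. C18 is set by the (E)-enoate lying equatorial on the forming chair, which puts C18–H axial and anti to C17–H (trans ring fusion). C9 is set by the larger silyloxymethyl group taking the pseudo-equatorial site and the methyl the pseudo-axial one, away from 1,3-diaxial contacts with the axial hydrogens on C11 and C17. The step needs hydrogen-atom transfer to the electron-rich alkene in preference to the enoate, which the polarity of the two alkenes secures, and facial selectivity at C9, which rests only on the size difference of the two C9 substituents.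

Step 17
Reactants: 21 methyl 2-[2-({[tert-butyl(dimethyl)silyl]oxy}methyl)-2,4a,7,7-tetramethyldecahydronaphthalen-1-yl]acetate
Product: 23 trans-fused δ-lactone (ring O–C8–C9–C18–C19–C20=O) on ring B, via C8-hydroxy C20 methyl ester 22 (not isolated)
Conditions: TBAF, THF, 0 °C to rt
Reagents that add atoms: none
Why: Fluoride desilylation gives an alkoxide that lactonises onto the methyl ester, the two equatorial arms on C9 and C18 being held gauche.

Step 18
Reactants: 23 trans-fused δ-lactone
Product: 24 C8-hydroxy C20 N-methoxy-N-methylamide of the ring A/B decalin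
Conditions: MeNH(OMe)·HCl, AlMe3, CH2Cl2, 0 °C to rt
Reagents that add atoms: N,O-dimethylhydroxylamine hydrochloride, CNOC.Cl
Why: Aluminium amide aminolysis of the lactone (Weinreb amide formation) frees the C8 alcohol and puts C20 in a form that later stops at the aldehyde level.

Step 19
Reactants: 24 C8-hydroxy C20 N-methoxy-N-methylamide
Product: 25 C8 aldehyde C20 N-methoxy-N-methylamide of the ring A/B decalin
Conditions: Dess–Martin periodinane, CH2Cl2, rt
Reagents that add atoms: none
Why: Dess–Martin oxidation of the neopentyl alcohol gives an aldehyde that cannot enolise because C9 is quaternary.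

Step 20
Reactants: 26 (R)-4-{[tert-butyl(dimethyl)silyl]oxy}cyclopent-2-en-1-one
Product: 27 trans-4-{[tert-butyl(dimethyl)silyl]oxy}-3-methyl-1-(trimethylsilyloxy)cyclopent-1-ene
Conditions: MeMgBr, CuBr·SMe2 (10 mol%), TMSCl, THF, −78 °C
Reagents that add atoms: methylmagnesium bromide, C[Mg]Br; chlorotrimethylsilane, C[Si](C)(C)Cl
Why: Copper-catalysed conjugate addition anti to the silyloxy group, with in situ O-silylation of the enolate to prevent β-elimination of the silyloxy group.

Step 21
Reactants: 27 trans-4-{[tert-butyl(dimethyl)silyl]oxy}-3-methyl-1-(trimethylsilyloxy)cyclopent-1-ene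
Product: 28 (4R)-4-{[tert-butyl(dimethyl)silyl]oxy}-3-methylcyclopent-2-en-1-one
Conditions: Pd(OAc)2 (1.05 equiv), MeCN, rt
Reagents that add atoms: none
Why: Saegusa–Ito oxidation, in which β-hydride elimination can only involve C6–H, so the β-methyl enone forms and the C5 stereocentre is kept.

Step 22
Reactants: 28 (4R)-4-{[tert-butyl(dimethyl)silyl]oxy}-3-methylcyclopent-2-en-1-one
Product: 30 (4R)-2-bromo-4-{[tert-butyl(dimethyl)silyl]oxy}-3-methylcyclopent-2-en-1-one, via trans-2,3-dibromo ketone 29 (not isolated)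
Conditions: Br2, CH2Cl2, 0 °C; then Et3N
Reagents that add atoms: bromine, BrBr
Why: Bromine addition followed by dehydrobromination gives the α-bromo enone, the standard entry to α-metallated enone equivalents.

Step 23
Reactants: 30 (4R)-2-bromo-4-{[tert-butyl(dimethyl)silyl]oxy}-3-methylcyclopent-2-en-1-one
Product: 31 (8R)-6-bromo-8-{[tert-butyl(dimethyl)silyl]oxy}-7-methyl-1,4-dioxaspiro[4.4]non-6-ene
Conditions: TMSOCH2CH2OTMS, TMSOTf (cat.), CH2Cl2, −78 to −20 °C
Reagents that add atoms: 1,2-bis(trimethylsilyloxy)ethane, C[Si](C)(C)OCCO[Si](C)(C)C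
Why: Aprotic ketalisation with the bis-silyl glycol tolerates the silyl ether and masks the C3 ketone for halogen–metal exchange.

Step 24
Reactants: 31 (8R)-6-bromo-8-{[tert-butyl(dimethyl)silyl]oxy}-7-methyl-1,4-dioxaspiro[4.4]non-6-ene; 25 C8 aldehyde C20 N-methoxy-N-methylamide
Product: 34 C8 allylic alcohols joining ring D (C7) to C8 (mixture of C8 epimers), via vinyllithium 32 (not isolated), via vinylmagnesium bromide 33 (not isolated)
Conditions: 31, t-BuLi (2 equiv), Et2O, −78 °C; MgBr2·OEt2; then 25, −78 to −40 °C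
Reagents that add atoms: none
Why: Halogen–lithium exchange, transmetalation to magnesium and 1,2-addition to the non-enolisable aldehyde, which should react far faster than the N-methoxy-N-methylamide at low temperature; the C8 configuration is corrected in the next two steps.

Step 25
Reactants: 34 C8 allylic alcohols (epimer mixture)
Product: 35 C8 ketone (cyclopentenyl ketone) with C20 N-methoxy-N-methylamide
Conditions: Dess–Martin periodinane, pyridine, CH2Cl2, rt
Reagents that add atoms: none
Why: Dess–Martin oxidation converges both C8 epimers on one ketone without touching the ketal or the silyl ether.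

Step 26
Reactants: 35 C8 ketone with C20 N-methoxy-N-methylamide
Product: 37 six-membered lactol (ring O–C8–C9–C18–C19–C20(OH)) with the target configuration at C8, via C8-hydroxy C20 aldehyde 36 (not isolated)
Conditions: i-Bu2AlH (4 equiv), CH2Cl2, −78 to −20 °C; aq. Rochelle salt
Reagents that add atoms: none
Why: Hydride reduction of the ketone under Felkin–Anh control (attack anti to the C9–C18 bond, C10 next to the carbonyl oxygen, methyl next to the ring D substituent) should set C8, while the amide stops at the aldehyde, which closes to the lactol with ring D equatorial.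

Step 27
Reactants: 37 lactol with C5 silyl ether
Product: 38 lactol with free C5 hydroxyl
Conditions: TBAF, AcOH, THF, rt
Reagents that add atoms: none
Why: Buffered fluoride cleavage of the only silyl ether frees the allylic C5 hydroxyl that directs the next step.

Step 28
Reactants: 38 lactol with free C5 hydroxyl
Product: 39 lactol with saturated ring D (C6 and C7 as in the target)
Conditions: [Ir(cod)(PCy3)(py)]PF6 (20 mol%), H2 (10 bar), CH2Cl2, rt
Reagents that add atoms: none
Why: Hydroxyl-directed hydrogenation: iridium bound to the C5 hydroxyl delivers both hydrogens to that face of the tetrasubstituted C6=C7 alkene, which leaves the C6 methyl and the C7–C8 bond cis to each other and trans to the C5 oxygen.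

Step 29
Reactants: 39 lactol with saturated ring D
Product: 40 C5,C8-diol carrying the allyl group C19–C20=CH2 on C18
Conditions: Ph3PCH3Br, KHMDS (4 equiv), THF, 0 °C to rt
Reagents that add atoms: methyltriphenylphosphonium bromide, C[P+](c1ccccc1)(c1ccccc1)c1ccccc1.[Br-]
Why: Wittig methylenation of the open hydroxy aldehyde form of the lactol installs the terminal alkene only after the hydrogenation and frees the C8 hydroxyl.

Step 30
Reactants: 40 C5,C8-diol with allyl group
Product: 41 C5,C8-bis(tert-butyldimethylsilyl) ether with allyl group and C3 ketal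
Conditions: TBSOTf, 2,6-lutidine, CH2Cl2, 0 °C to rt
Reagents that add atoms: tert-butyldimethylsilyl trifluoromethanesulfonate, CC(C)(C)[Si](C)(C)OS(=O)(=O)C(F)(F)F
Why: Silyl triflate silylation protects both secondary alcohols, including the hindered C8 hydroxyl, so that no β-hydroxy ketone is exposed later.

Step 31
Reactants: 41 C5,C8-bis-silyl ether with C3 ketal
Product: 42 C3 ketone (cyclopentanone) with C5,C8-bis-silyl ether and allyl group
Conditions: PPTS, acetone/H2O, 45 °C
Reagents that add atoms: water, O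
Why: Mild acid hydrolysis of the dioxolane is chosen to avoid enolisation at C7 and β-elimination of the silyloxy groups.

Step 32
Reactants: 42 C3 ketone
Product: 43 C3 tertiary isopropenyl carbinol (isopropenyl cis to C7–H)
Conditions: isopropenylmagnesium bromide, CeCl3, THF, −78 °C
Reagents that add atoms: isopropenylmagnesium bromide, CC(=C)[Mg]Br
Why: Organocerium 1,2-addition to the enolisable ketone brings in C2 and C1, attack being expected anti to the C7 substituent; the C3 configuration is erased two steps later.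

Step 33
Reactants: 43 C3 tertiary isopropenyl carbinol
Product: 44 tetracyclic tertiary allylic alcohol with the C2=C20 alkene in ring C
Conditions: second-generation Hoveyda–Grubbs catalyst (10 mol%), toluene, 1 mM, 100 °C
Reagents that add atoms: none
Why: Ring-closing metathesis: the ruthenium carbene loads at the allyl terminus and closes onto the isopropenyl group to give the trisubstituted cyclooctene, whose geometry is fixed by the ring.

Step 34
Reactants: 44 tetracyclic tertiary allylic alcohol
Product: 45 C5,C8-bis(tert-butyldimethylsilyl) ether of the target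
Conditions: Et3SiH, BF3·OEt2, CH2Cl2, −78 °C
Reagents that add atoms: none
Why: Ionic hydrogenation with allylic transposition: the C3–C2–C20 allyl cation should take hydride at the less hindered secondary C20, which leaves the more stable tetrasubstituted C2=C3 alkene.

Step 35
Reactants: 45 C5,C8-bis-silyl ether of the target
Product: 46 CNP0213887.1
Conditions: TBAF, THF, 60 °C
Reagents that add atoms: none
Why: Fluoride desilylation under basic conditions frees both hydroxyls without risk to the tetrasubstituted alkene.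

**Compound list**

1 | dimedone (5,5-dimethylcyclohexane-1,3-dione) | CC1(C)CC(=O)CC(=O)C1 | starting material
2 | 3-(2-methylpropoxy)-5,5-dimethylcyclohex-2-en-1-one | CC(C)COC1=CC(=O)CC(C)(C)C1 | intermediate
3 | 3-(2-methylpropoxy)-5,5-dimethylcyclohex-2-en-1-ol (racemic) | CC(C)COC1=CC(O)CC(C)(C)C1 | intermediate (not isolated)
4 | 5,5-dimethylcyclohex-2-en-1-one | O=C1C=CCC(C)(C)C1 | intermediate
5 | 2-iodo-5,5-dimethylcyclohex-2-en-1-one | O=C1C(I)=CCC(C)(C)C1 | intermediate
6 | 4,4-diethoxybut-1-ene | C=CCC(OCC)OCC | starting material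
7 | 9-(4,4-diethoxybutyl)-9-borabicyclo[3.3.1]nonane | CCOC(CCCB1C2CCCC1CCC2)OCC | intermediate (not isolated)
8 | 2-(4,4-diethoxybutyl)-5,5-dimethylcyclohex-2-en-1-one | O=C1CC(C)(C)CC=C1CCCC(OCC)OCC | intermediate
9 | (1S)-2-(4,4-diethoxybutyl)-5,5-dimethylcyclohex-2-en-1-ol | O[C@H]1CC(C)(C)CC=C1CCCC(OCC)OCC | intermediate
10 | tributyl({[(1S)-2-(4,4-diethoxybutyl)-5,5-dimethylcyclohex-2-en-1-yl]oxy}methyl)stannane | CCCC[Sn](CCCC)(CCCC)CO[C@H]1CC(C)(C)CC=C1CCCC(OCC)OCC | intermediate
11 | {[(1S)-2-(4,4-diethoxybutyl)-5,5-dimethylcyclohex-2-en-1-yl]oxy}methyllithium | [Li]CO[C@H]1CC(C)(C)CC=C1CCCC(OCC)OCC | intermediate (not isolated)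
12 | [(1R)-2-(4,4-diethoxybutyl)-5,5-dimethylcyclohex-2-en-1-yl]methanol | OC[C@@H]1CC(C)(C)CC=C1CCCC(OCC)OCC | intermediate
13 | [1-(4,4-diethoxybutyl)-4,4-dimethylbicyclo[4.1.0]heptan-2-yl]methanol, cyclopropane CH2 cis to CH2OH | OC[C@@H]1CC(C)(C)C[C@@H]2C[C@]12CCCC(OCC)OCC | intermediate
14 | [(1R,2R)-2-(4,4-diethoxybutyl)-2,5,5-trimethylcyclohexyl]methanol | OC[C@@H]1CC(C)(C)CC[C@@]1(C)CCCC(OCC)OCC | intermediate
15 | (1R,2R)-2-(4,4-diethoxybutyl)-2,5,5-trimethylcyclohexane-1-carbaldehyde | O=C[C@@H]1CC(C)(C)CC[C@@]1(C)CCCC(OCC)OCC | intermediate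
16 | methyl (2E)-3-[(1S,2R)-2-(4,4-diethoxybutyl)-2,5,5-trimethylcyclohexyl]prop-2-enoate | COC(=O)/C=C/[C@@H]1CC(C)(C)CC[C@@]1(C)CCCC(OCC)OCC | intermediate
17 | methyl (2E)-3-[(1S,2R)-2,5,5-trimethyl-2-(4-oxobutyl)cyclohexyl]prop-2-enoate | COC(=O)/C=C/[C@@H]1CC(C)(C)CC[C@@]1(C)CCCC=O | intermediate
18 | methyl (2E)-3-[(1S,2S)-2-(3-formylbut-3-en-1-yl)-2,5,5-trimethylcyclohexyl]prop-2-enoate | COC(=O)/C=C/[C@@H]1CC(C)(C)CC[C@@]1(C)CCC(=C)C=O | intermediate
19 | methyl (2E)-3-{(1S,2S)-2-[3-(hydroxymethyl)but-3-en-1-yl]-2,5,5-trimethylcyclohexyl}prop-2-enoate | COC(=O)/C=C/[C@@H]1CC(C)(C)CC[C@@]1(C)CCC(=C)CO | intermediate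
20 | methyl (2E)-3-[(1S,2S)-2-(3-{[tert-butyl(dimethyl)silyl]oxymethyl}but-3-en-1-yl)-2,5,5-trimethylcyclohexyl]prop-2-enoate (cyclisation precursor) | COC(=O)/C=C/[C@@H]1CC(C)(C)CC[C@@]1(C)CCC(=C)CO[Si](C)(C)C(C)(C)C | intermediate
21 | methyl 2-[2-({[tert-butyl(dimethyl)silyl]oxy}methyl)-2,4a,7,7-tetramethyldecahydronaphthalen-1-yl]acetate, trans-decalin, C9 methyl axial | C(O[Si](C)(C)C(C)(C)C)[C@@]1(C)CC[C@]2(C)CCC(C)(C)C[C@H]2[C@@H]1CC(=O)OC | intermediate
22 | C8-hydroxy C20 methyl ester of the ring A/B decalin | OC[C@@]1(C)CC[C@]2(C)CCC(C)(C)C[C@H]2[C@@H]1CC(=O)OC | intermediate (not isolated)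
23 | trans-fused δ-lactone (O–C8, C20=O) on ring B | O=C1OC[C@@]2(C)CC[C@]3(C)CCC(C)(C)C[C@H]3[C@@H]2C1 | intermediate
24 | C8-hydroxy C20 N-methoxy-N-methylamide | OC[C@@]1(C)CC[C@]2(C)CCC(C)(C)C[C@H]2[C@@H]1CC(=O)N(C)OC | intermediate
25 | C8 aldehyde C20 N-methoxy-N-methylamide | O=C[C@@]1(C)CC[C@]2(C)CCC(C)(C)C[C@H]2[C@@H]1CC(=O)N(C)OC | intermediate
26 | (R)-4-{[tert-butyl(dimethyl)silyl]oxy}cyclopent-2-en-1-one | O=C1C[C@@H](O[Si](C)(C)C(C)(C)C)C=C1 | starting material
27 | trans-4-{[tert-butyl(dimethyl)silyl]oxy}-3-methyl-1-(trimethylsilyloxy)cyclopent-1-ene | C[Si](C)(C)OC=1C[C@@H](O[Si](C)(C)C(C)(C)C)[C@H](C)C=1 | intermediate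
28 | (4R)-4-{[tert-butyl(dimethyl)silyl]oxy}-3-methylcyclopent-2-en-1-one | O=C1C[C@@H](O[Si](C)(C)C(C)(C)C)C(C)=C1 | intermediate
29 | trans-2,3-dibromo-4-{[tert-butyl(dimethyl)silyl]oxy}-3-methylcyclopentan-1-one (anti adduct, C2/C3 not assigned) | O=C1C[C@@H](O[Si](C)(C)C(C)(C)C)C(C)(Br)C1Br | intermediate (not isolated)
30 | (4R)-2-bromo-4-{[tert-butyl(dimethyl)silyl]oxy}-3-methylcyclopent-2-en-1-one | O=C1C[C@@H](O[Si](C)(C)C(C)(C)C)C(C)=C1Br | intermediate
31 | (8R)-6-bromo-8-{[tert-butyl(dimethyl)silyl]oxy}-7-methyl-1,4-dioxaspiro[4.4]non-6-ene | C12(OCCO1)C[C@@H](O[Si](C)(C)C(C)(C)C)C(C)=C2Br | intermediate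
32 | ring D vinyllithium from 31 | C12(OCCO1)C[C@@H](O[Si](C)(C)C(C)(C)C)C(C)=C2[Li] | intermediate (not isolated)
33 | ring D vinylmagnesium bromide from 31 | C12(OCCO1)C[C@@H](O[Si](C)(C)C(C)(C)C)C(C)=C2[Mg]Br | intermediate (not isolated)
34 | C8 allylic alcohols, ring D (C3 ketal, C5 silyl ether, C6=C7) joined to the decalin, C20 N-methoxy-N-methylamide (C8 epimers) | C12(OCCO1)C[C@@H](O[Si](C)(C)C(C)(C)C)C(C)=C2C(O)[C@@]3(C)CC[C@]4(C)CCC(C)(C)C[C@H]4[C@@H]3CC(=O)N(C)OC | intermediate
35 | C8 ketone of 34 | C12(OCCO1)C[C@@H](O[Si](C)(C)C(C)(C)C)C(C)=C2C(=O)[C@@]3(C)CC[C@]4(C)CCC(C)(C)C[C@H]4[C@@H]3CC(=O)N(C)OC | intermediate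
36 | C8-hydroxy (target configuration) C20 aldehyde | C12(OCCO1)C[C@@H](O[Si](C)(C)C(C)(C)C)C(C)=C2[C@@H](O)[C@@]3(C)CC[C@]4(C)CCC(C)(C)C[C@H]4[C@@H]3CC=O | intermediate (not isolated)
37 | lactol (O–C8, C20–OH, anomers) with C5 silyl ether and C6=C7 | C12(OCCO1)C[C@@H](O[Si](C)(C)C(C)(C)C)C(C)=C2[C@@H](O5)[C@@]3(C)CC[C@]4(C)CCC(C)(C)C[C@H]4[C@@H]3CC5O | intermediate
38 | lactol with free C5 hydroxyl and C6=C7 | C12(OCCO1)C[C@@H](O)C(C)=C2[C@@H](O5)[C@@]3(C)CC[C@]4(C)CCC(C)(C)C[C@H]4[C@@H]3CC5O | intermediate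
39 | lactol with saturated ring D, C5–C8 as in the target | C12(OCCO1)C[C@@H](O)[C@H](C)[C@@H]2[C@@H](O5)[C@@]3(C)CC[C@]4(C)CCC(C)(C)C[C@H]4[C@@H]3CC5O | intermediate
40 | C5,C8-diol with C3 ketal and allyl group on C18 | C12(OCCO1)C[C@@H](O)[C@H](C)[C@@H]2[C@@H](O)[C@@]3(C)CC[C@]4(C)CCC(C)(C)C[C@H]4[C@@H]3CC=C | intermediate
41 | C5,C8-bis(tert-butyldimethylsilyl) ether of 40 | C12(OCCO1)C[C@@H](O[Si](C)(C)C(C)(C)C)[C@H](C)[C@@H]2[C@@H](O[Si](C)(C)C(C)(C)C)[C@@]3(C)CC[C@]4(C)CCC(C)(C)C[C@H]4[C@@H]3CC=C | intermediate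
42 | C3 ketone with C5,C8-bis-silyl ether and allyl group | O=C1C[C@@H](O[Si](C)(C)C(C)(C)C)[C@H](C)[C@@H]1[C@@H](O[Si](C)(C)C(C)(C)C)[C@@]2(C)CC[C@]3(C)CCC(C)(C)C[C@H]3[C@@H]2CC=C | intermediate
43 | C3 tertiary isopropenyl carbinol (isopropenyl cis to C7–H) | CC(=C)[C@@]1(O)C[C@@H](O[Si](C)(C)C(C)(C)C)[C@H](C)[C@@H]1[C@@H](O[Si](C)(C)C(C)(C)C)[C@@]2(C)CC[C@]3(C)CCC(C)(C)C[C@H]3[C@@H]2CC=C | intermediate
44 | tetracyclic C3 tertiary allylic alcohol with C2=C20 in ring C | O[C@@]12C[C@@H](O[Si](C)(C)C(C)(C)C)[C@H](C)[C@@H]2[C@@H](O[Si](C)(C)C(C)(C)C)[C@@]2(C)CC[C@]3(C)CCC(C)(C)C[C@H]3[C@@H]2C/C=C1/C | intermediate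
45 | C5,C8-bis(tert-butyldimethylsilyl) ether of the target | C/C1=C2\C[C@@H](O[Si](C)(C)C(C)(C)C)[C@H](C)[C@@H]2[C@@H](O[Si](C)(C)C(C)(C)C)[C@@]2(C)CC[C@]3(C)CCC(C)(C)C[C@H]3[C@@H]2CC1 | intermediate
46 | CNP0213887.1 | C/C1=C2\C[C@@H](O)[C@H](C)[C@@H]2[C@@H](O)[C@@]2(C)CC[C@]3(C)CCC(C)(C)C[C@H]3[C@@H]2CC1 | target

**Step count**

Total steps: 35. Longest linear sequence: 31 steps (steps 1–19 and 24–35); the ring D fragment (steps 20–23) joins at step 24.

**Steps most likely to fail**

Step 16 (key cyclisation). What may go wrong is poor facial selectivity at C9, because the methyl and the silyloxymethyl group differ little in size, or reduction of the alkene without cyclisation. The fallback sets out from enal 18 and gives the C8 substituent a branch. Trimethyl orthoformate and PPTS in methanol should convert 18 into the dimethyl acetal enoate F1. The same iron-hydride cyclisation should then give the decalin acetal F2, with the branched acetal group clearly preferring the pseudo-equatorial site. Dilute aqueous acid should give the aldehyde ester F3, and NaBH4 in methanol should reduce it to hydroxy ester 22, which closes to lactone 23 on warming with a trace of DBU in toluene. The route is rejoined at 23.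

Step 33 (ring-closing metathesis). What may go wrong is failure of the carbene to engage the hindered isopropenyl group next to the fully substituted C3, leading to dimerisation at the allyl terminus. The fallback sets out from lactol 39 and closes ring C by carbonyl coupling. Wittig reaction of 39 with the ylide from (1-methoxyethyl)triphenylphosphonium chloride should give the enol ether diol F4. Silylation with TBSOTf and 2,6-lutidine should give the bis-silyl ether F5. Dilute aqueous acid should hydrolyse the enol ether and the dioxolane to the C2 methyl ketone/C3 cyclopentanone diketone F6. Intramolecular McMurry coupling (TiCl3(DME)1.5, Zn–Cu, DME, reflux, slow addition) should then form the tetrasubstituted C2=C3 alkene directly and give 45, where the route is rejoined.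

Step 34 (ionic hydrogenation). What may go wrong is loss of a proton from the allyl cation to give dienes, hydride capture at C3, or loss of a silyl ether under the Lewis acid. The fallback sets out from 44 and avoids the free cation. KHMDS and methyl chloroformate should give the tertiary allylic methyl carbonate F7. Pd(PPh3)4 with LiBHEt3 in THF should form the π-allyl palladium complex and deliver hydride to its less hindered C20 terminus, giving 45, where the route is rejoined.

**Further compounds**

F1 | step 16 | methyl (2E)-3-{(1S,2S)-2-[3-(dimethoxymethyl)but-3-en-1-yl]-2,5,5-trimethylcyclohexyl}prop-2-enoate | COC(=O)/C=C/[C@@H]1CC(C)(C)CC[C@@]1(C)CCC(=C)C(OC)OC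
F2 | step 16 | methyl 2-[2-(dimethoxymethyl)-2,4a,7,7-tetramethyldecahydronaphthalen-1-yl]acetate, trans-decalin, configuration as 21 | C(OC)(OC)[C@@]1(C)CC[C@]2(C)CCC(C)(C)C[C@H]2[C@@H]1CC(=O)OC
F3 | step 16 | methyl 2-(2-formyl-2,4a,7,7-tetramethyldecahydronaphthalen-1-yl)acetate, configuration as 21 | O=C[C@@]1(C)CC[C@]2(C)CCC(C)(C)C[C@H]2[C@@H]1CC(=O)OC
F4 | step 33 | C5,C8-diol with C3 ketal and a 3-methoxybut-2-enyl group on C18 (enol ether, E/Z mixture) | C12(OCCO1)C[C@@H](O)[C@H](C)[C@@H]2[C@@H](O)[C@@]3(C)CC[C@]4(C)CCC(C)(C)C[C@H]4[C@@H]3CC=C(C)OC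
F5 | step 33 | C5,C8-bis(tert-butyldimethylsilyl) ether of F4 | C12(OCCO1)C[C@@H](O[Si](C)(C)C(C)(C)C)[C@H](C)[C@@H]2[C@@H](O[Si](C)(C)C(C)(C)C)[C@@]3(C)CC[C@]4(C)CCC(C)(C)C[C@H]4[C@@H]3CC=C(C)OC
F6 | step 33 | diketone: C3 cyclopentanone and C2 methyl ketone (3-oxobutyl on C18), C5,C8-bis-silyl ether | O=C1C[C@@H](O[Si](C)(C)C(C)(C)C)[C@H](C)[C@@H]1[C@@H](O[Si](C)(C)C(C)(C)C)[C@@]2(C)CC[C@]3(C)CCC(C)(C)C[C@H]3[C@@H]2CCC(C)=O
F7 | step 34 | methyl carbonate of the C3 tertiary allylic alcohol 44 | COC(=O)O[C@@]12C[C@@H](O[Si](C)(C)C(C)(C)C)[C@H](C)[C@@H]2[C@@H](O[Si](C)(C)C(C)(C)C)[C@@]2(C)CC[C@]3(C)CCC(C)(C)C[C@H]3[C@@H]2C/C=C1/C
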